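**Retrosynthetic overview**
- The strategy rests on ring A: the free C6–OH lies para to the ring oxygen O1 on C8a, with OMe on C5 and C7 and H on C8, and O1 and C4a are linked by the C2–C3–C4 chain. This is the 4-alkoxyphenol pattern of a Dötz benzannulation whose alkyne hangs from the carbene oxygen.
- Bonds C8a–C4a, C5–C6 and C6–C7 are cut together, opening rings C and A to the chromium carbene complex 15 (carbene carbon = C8a, vinyl carbons = C8 and C7, a CO ligand = C6, alkyne carbons = C4a and C5).
- O1–C8a is cut by acyloxy/alkoxy exchange at the carbene carbon, giving hydroxy ynone 6 and acylchromate 13 (from a Z-bromovinyl ether and Cr(CO)6).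
- C4–C4a is cut to Weinreb amide 3 and lithium methoxyacetylide; the C2 stereocentre comes from asymmetric hydrogenation of keto ester 1.
- Ring order: the dimethoxyphenyl ring is bought; ring C and then ring A close in the same last operation.

Key step: step 7

Remark: RuCl2[(R)-BINAP] is assumed to be the catalyst enantiomer that gives the S carbinol from an aryl β-keto ester (the mirror-image ligand would be taken otherwise). The SMILES of the chromium complexes draw metal–ligand bonds formally, with the η6-bound Cr(CO)3 of 16 as a dot-joined fragment.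

**Step 1**
Reactants: 1 ethyl 3-(3,4-dimethoxyphenyl)-3-oxopropanoate
Product: 2 ethyl (S)-3-(3,4-dimethoxyphenyl)-3-hydroxypropanoate
Conditions: H2 (50 atm), RuCl2[(R)-BINAP] (0.5 mol %), EtOH, 35 °C
Reagents that add atoms: none
Why: Noyori asymmetric hydrogenation of a β-keto ester, in which the ester carbonyl chelates ruthenium and the (R)-BINAP ligand should deliver hydride to the ketone face that gives the S carbinol (the spatial sense that gives (R)-3-hydroxybutanoate from acetoacetate, the descriptor changing only because aryl outranks CH2CO2Et); this sets C2 of the target.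

**Step 2**
Reactants: 2 ethyl (S)-3-(3,4-dimethoxyphenyl)-3-hydroxypropanoate
Product: 3 (S)-3-(3,4-dimethoxyphenyl)-3-hydroxy-N-methoxy-N-methylpropanamide
Conditions: MeNHOMe·HCl (2 equiv), i-PrMgCl (5 equiv), THF, −20 → 0 °C; aq. NH4Cl
Reagents that add atoms: N,O-dimethylhydroxylamine hydrochloride, CNOC.Cl
Why: Grignard-mediated Weinreb amidation, in which the chloromagnesium amide attacks the ester at low temperature while the hydroxyl is only held as its magnesium alkoxide, so the stereocentre is not touched.

**Step 3**
Reactants: 3 (S)-3-(3,4-dimethoxyphenyl)-3-hydroxy-N-methoxy-N-methylpropanamide; 4 chloroacetaldehyde dimethyl acetal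
Product: 6 (S)-5-(3,4-dimethoxyphenyl)-5-hydroxy-1-methoxypent-1-yn-3-one, via lithium methoxyacetylide 5 (not isolated)
Conditions: Et2NH (10.5 equiv), n-BuLi (10.5 equiv), THF, 0 °C; 4 (3.5 equiv), 0 °C; then 3, −78 → −30 °C; inverse quench into cold aq. NaH2PO4 (pH 4–5), extract cold, use at once
Reagents that add atoms: none
Why: Lithium diethylamide should take the chloroacetal through loss of methanol, loss of HCl and deprotonation to the alkoxyacetylide, which acylates on the Weinreb amide through a chelated tetrahedral adduct that cannot over-add (acetylide acylation of a Weinreb amide); the weakly acidic inverse quench protonates the amines before the ynone is released, so amine conjugate addition and alkoxide-driven oxa-Michael closure should not compete.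

**Step 4**
Reactants: 7 methyl vinyl ether
Product: 9 (Z)-1-bromo-2-methoxyethene, via 1,2-dibromo-1-methoxyethane 8 (not isolated)
Conditions: Br2, pentane, −78 °C; then PhNEt2, 95 °C, distil
Reagents that add atoms: bromine, BrBr
Why: Electrophilic bromine addition to the enol ether followed by amine-induced dehydrobromination, which removes the labile α-bromo ether bromide and, as with the ethoxy analogue, should favour the cis (Z) β-bromovinyl ether.

**Step 5**
Reactants: 9 (Z)-1-bromo-2-methoxyethene; 10 chromium hexacarbonyl Cr(CO)6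
Product: 13 tetramethylammonium pentacarbonyl[(Z)-3-methoxy-1-oxidoprop-2-enylidene]chromate, via (Z)-2-methoxyvinyllithium 11 (not isolated), via lithium acylchromate 12 (not isolated)
Conditions: t-BuLi (2 equiv), Et2O, −78 °C; cannula into Cr(CO)6, THF, −78 → 0 °C; evaporate; Me4NBr, degassed H2O, 0 °C; CH2Cl2 extraction
Reagents that add atoms: tetramethylammonium bromide, C[N+](C)(C)C.[Br-]
Why: Bromine–lithium exchange with retention of alkene geometry gives the chelation-stabilised vinyllithium, which adds to a carbonyl ligand of Cr(CO)6 (Fischer acylmetalate synthesis), and cation exchange gives a salt that can be handled and O-acylated cleanly.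

**Step 6**
Reactants: 13 tetramethylammonium pentacarbonyl[(Z)-3-methoxy-1-oxidoprop-2-enylidene]chromate; 6 (S)-5-(3,4-dimethoxyphenyl)-5-hydroxy-1-methoxypent-1-yn-3-one
Product: 15 pentacarbonyl{(Z)-1-[(1S)-1-(3,4-dimethoxyphenyl)-5-methoxy-3-oxopent-4-ynyloxy]-3-methoxyprop-2-enylidene}chromium, via acetoxycarbene complex 14 (not isolated)
Conditions: AcBr (1.0 equiv), CH2Cl2, −40 °C; then 6 (0.8 equiv), −40 → −10 °C, dark, Ar; cold filtration through SiO2, use at once
Reagents that add atoms: none
Why: O-acylation of the acylchromate gives a strongly electrophilic acyloxycarbene complex whose carbene carbon undergoes addition–elimination with the secondary hydroxyl of 6 (acyloxy/alkoxy exchange of Fischer carbene complexes) without base, so the C2–O bond is never broken and the S configuration is retained.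

**Step 7**
Reactants: 15 pentacarbonyl{(Z)-1-[(1S)-1-(3,4-dimethoxyphenyl)-5-methoxy-3-oxopent-4-ynyloxy]-3-methoxyprop-2-enylidene}chromium
Product: 17 (S)-2-(3,4-dimethoxyphenyl)-6-hydroxy-5,7-dimethoxychroman-4-one, via tricarbonylchromium arene complex 16 (not isolated)
Conditions: THF (0.005 M), 55 °C, Ar; then air, daylight, MeCN–Et2O, rt
Reagents that add atoms: none
Why: Proposed new method: thermal loss of one CO from 15 should let the tethered alkyne coordinate and insert into the Cr=C8a bond with C4a bonding to C8a, which closes ring C in a 6-exo mode across the O1–C2–C3–C4 tether and leaves a methoxy-stabilised chromium vinylcarbene at C5. Migration of a CO ligand to C5 gives the chromium-bound dienylketene with C6 as the ketene carbon, 6π-electrocyclisation joins C6 to C7 to close ring A, and shift of the C7 hydrogen to oxygen gives the 6-phenol as its Cr(CO)3 complex 16, which air and light decomplex. The closest known reaction type is the intramolecular Dötz benzannulation of alkoxy(alkenyl or aryl)carbene chromium complexes that carry the alkyne on the carbene oxygen, which gives chroman-type hydroquinone monoethers; untested here are the β-methoxyvinyl carbene substituent and an acyl-substituted ynol ether as the alkyne. No stereocentre is formed, and C2 keeps its S configuration because no bond to it is made or broken and no base is present. The step needs C4a rather than C5 to bond to C8a, which the three-atom tether enforces because the reverse orientation would require a strained bridged metallacycle, and it needs phenol formation over five-membered annulation or capture of the ketene by the C4 carbonyl, which the chromium alkenylcarbene in dilute THF and the fast electrocyclisation should favour.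

**Compound list**
1 | ethyl 3-(3,4-dimethoxyphenyl)-3-oxopropanoate | CCOC(=O)CC(=O)c1ccc(OC)c(OC)c1 | starting material
2 | ethyl (S)-3-(3,4-dimethoxyphenyl)-3-hydroxypropanoate | CCOC(=O)C[C@H](O)c1ccc(OC)c(OC)c1 | intermediate
3 | (S)-3-(3,4-dimethoxyphenyl)-3-hydroxy-N-methoxy-N-methylpropanamide | COc1ccc([C@@H](O)CC(=O)N(C)OC)cc1OC | intermediate
4 | chloroacetaldehyde dimethyl acetal | COC(OC)CCl | starting material
5 | lithium methoxyacetylide | [Li]C#COC | intermediate
6 | (S)-5-(3,4-dimethoxyphenyl)-5-hydroxy-1-methoxypent-1-yn-3-one | COc1ccc([C@@H](O)CC(=O)C#COC)cc1OC | intermediate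
7 | methyl vinyl ether | COC=C | starting material
8 | 1,2-dibromo-1-methoxyethane | COC(Br)CBr | intermediate
9 | (Z)-1-bromo-2-methoxyethene | CO/C=C\Br | intermediate
10 | chromium hexacarbonyl Cr(CO)6 | O=C=[Cr](=C=O)(=C=O)(=C=O)(=C=O)=C=O | starting material
11 | (Z)-2-methoxyvinyllithium | [Li]/C=C\OC | intermediate
12 | lithium pentacarbonyl[(Z)-3-methoxy-1-oxidoprop-2-enylidene]chromate (lithium acylchromate) | CO/C=C\C([O-])=[Cr](=C=O)(=C=O)(=C=O)(=C=O)=C=O.[Li+] | intermediate
13 | tetramethylammonium pentacarbonyl[(Z)-3-methoxy-1-oxidoprop-2-enylidene]chromate | CO/C=C\C([O-])=[Cr](=C=O)(=C=O)(=C=O)(=C=O)=C=O.C[N+](C)(C)C | intermediate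
14 | pentacarbonyl[(Z)-1-acetoxy-3-methoxyprop-2-enylidene]chromium (acetoxycarbene complex) | CO/C=C\C(OC(C)=O)=[Cr](=C=O)(=C=O)(=C=O)(=C=O)=C=O | intermediate
15 | pentacarbonyl{(Z)-1-[(1S)-1-(3,4-dimethoxyphenyl)-5-methoxy-3-oxopent-4-ynyloxy]-3-methoxyprop-2-enylidene}chromium | COc1ccc([C@@H](OC(/C=C\OC)=[Cr](=C=O)(=C=O)(=C=O)(=C=O)=C=O)CC(=O)C#COC)cc1OC | intermediate
16 | tricarbonylchromium arene complex of 17, Cr(CO)3 η6-bound to ring A | COc1ccc([C@@H]2CC(=O)c3c(cc(OC)c(O)c3OC)O2)cc1OC.O=C=[Cr](=C=O)=C=O | intermediate
17 | (S)-2-(3,4-dimethoxyphenyl)-6-hydroxy-5,7-dimethoxychroman-4-one | COc1ccc([C@@H]2CC(=O)c3c(cc(OC)c(O)c3OC)O2)cc1OC | target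

**Step count**
Total steps: 7. Longest linear sequence: 5 steps (1 → 2 → 3 → 6 → 15 → 17; steps 1, 2, 3, 6, 7).

**Steps most likely to fail**

Step 7 (proposed new method). After alkyne insertion the methoxy-stabilised vinylcarbene may fail to take up CO and give five-membered annulation, the ketene may be intercepted by the C4 carbonyl oxygen, or the donor-substituted carbene may lose CO too slowly and decompose. The fallback uses known chemistry, sets out from 1 and comes back at 17.
- Keto ester 1 would be hydrogenated with the mirror-image catalyst RuCl2[(S)-BINAP] to ethyl (R)-3-(3,4-dimethoxyphenyl)-3-hydroxypropanoate F1.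
- Syringaldehyde would be benzylated (BnBr, K2CO3, DMF) to 4-(benzyloxy)-3,5-dimethoxybenzaldehyde F2 and taken by Dakin-type Baeyer–Villiger oxidation (mCPBA, CH2Cl2; then K2CO3, MeOH) to 4-(benzyloxy)-3,5-dimethoxyphenol F3.
- Mitsunobu etherification of F1 with F3 (PPh3, DIAD, toluene, 0 °C) should give, with inversion, ethyl (S)-3-[4-(benzyloxy)-3,5-dimethoxyphenoxy]-3-(3,4-dimethoxyphenyl)propanoate F4.
- Neutral ester cleavage with Me3SnOH (1,2-dichloroethane, 80 °C), chosen to avoid β-elimination of the phenoxide, would give (S)-3-[4-(benzyloxy)-3,5-dimethoxyphenoxy]-3-(3,4-dimethoxyphenyl)propanoic acid F5.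
- Intramolecular Friedel–Crafts acylation (trifluoroacetic anhydride, CH2Cl2, 0 °C) at one of the two equivalent positions ortho to the ether oxygen would close ring C to (S)-6-(benzyloxy)-2-(3,4-dimethoxyphenyl)-5,7-dimethoxychroman-4-one F6.
- Hydrogenolysis (H2, Pd/C, EtOAc) would give 17.

Step 6. Exchange at the hindered benzylic hydroxyl may be slower than decay of the acyloxycarbene, the liberated acetic acid may add to the ynol ether, or the complex may cyclise prematurely and uncontrolled. The fallback leaves the carbene tether, sets out from 2 and comes back at 17; it forms the C2–O1 aryl ether with retention.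
- Commercial 4-bromo-2,6-dimethoxyphenol would be benzylated (BnBr, K2CO3, DMF) to 2-(benzyloxy)-5-bromo-1,3-dimethoxybenzene F7.
- Bromine–lithium exchange and borylation (n-BuLi, B(Oi-Pr)3, THF, −78 °C; then aq. KHF2) would give potassium [4-(benzyloxy)-3,5-dimethoxyphenyl]trifluoroborate F8.
- Chan–Lam-type oxidative O-arylation of alcohol 2 with F8 (Cu(OAc)2·H2O cat., DMAP, 4 Å MS, O2, CH2Cl2, rt) should give the aryl ether F4 directly in the S series, since the C–O bond of 2 is not broken.
- From F4 the sequence described above through acid F5 and benzyl flavanone F6 leads to 17.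

Step 3. The liberated amines may add to the ynone at the quench, the hydroxy ynone may close by 6-endo oxa-Michael addition, or the dianion may fragment by retro-aldol reaction. The fallback separates release of the hydroxy ynone from the basic acylation; it sets out from 3 and comes back at 6.
- Amide 3 would be silylated (Et3SiCl, imidazole, DMF) to (S)-3-(3,4-dimethoxyphenyl)-N-methoxy-N-methyl-3-(triethylsilyloxy)propanamide F9.
- Acylation of lithium methoxyacetylide 5 on F9 (THF, −78 °C; cold aq. NaHSO4 quench, which the silyl ether tolerates) would give (S)-5-(3,4-dimethoxyphenyl)-1-methoxy-5-(triethylsilyloxy)pent-1-yn-3-one F10, which can be purified.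
- Pyridine-buffered HF·pyridine (THF, 0 °C) would unmask 6 immediately before step 6.

**Further compounds**
F1 | step 7 | ethyl (R)-3-(3,4-dimethoxyphenyl)-3-hydroxypropanoate | CCOC(=O)C[C@@H](O)c1ccc(OC)c(OC)c1
F2 | step 7 | 4-(benzyloxy)-3,5-dimethoxybenzaldehyde | COc1cc(C=O)cc(OC)c1OCc1ccccc1
F3 | step 7 | 4-(benzyloxy)-3,5-dimethoxyphenol | COc1cc(O)cc(OC)c1OCc1ccccc1
F4 | step 7 | ethyl (S)-3-[4-(benzyloxy)-3,5-dimethoxyphenoxy]-3-(3,4-dimethoxyphenyl)propanoate | CCOC(=O)C[C@H](Oc1cc(OC)c(OCc2ccccc2)c(OC)c1)c1ccc(OC)c(OC)c1
F5 | step 7 | (S)-3-[4-(benzyloxy)-3,5-dimethoxyphenoxy]-3-(3,4-dimethoxyphenyl)propanoic acid | OC(=O)C[C@H](Oc1cc(OC)c(OCc2ccccc2)c(OC)c1)c1ccc(OC)c(OC)c1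
F6 | step 7 | (S)-6-(benzyloxy)-2-(3,4-dimethoxyphenyl)-5,7-dimethoxychroman-4-one | COc1ccc([C@@H]2CC(=O)c3c(cc(OC)c(OCc4ccccc4)c3OC)O2)cc1OC
F7 | step 6 | 2-(benzyloxy)-5-bromo-1,3-dimethoxybenzene | COc1cc(Br)cc(OC)c1OCc1ccccc1
F8 | step 6 | potassium [4-(benzyloxy)-3,5-dimethoxyphenyl]trifluoroborate | COc1cc([B-](F)(F)F)cc(OC)c1OCc1ccccc1.[K+]
F9 | step 3 | (S)-3-(3,4-dimethoxyphenyl)-N-methoxy-N-methyl-3-(triethylsilyloxy)propanamide | COc1ccc([C@@H](O[Si](CC)(CC)CC)CC(=O)N(C)OC)cc1OC
F10 | step 3 | (S)-5-(3,4-dimethoxyphenyl)-1-methoxy-5-(triethylsilyloxy)pent-1-yn-3-one | COc1ccc([C@@H](O[Si](CC)(CC)CC)CC(=O)C#COC)cc1OC
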